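The readings below are of the product, and the first thing I ask is whether product changes its own making.

| flask | substrate | coupling partner | product | time |
|---|---|---|---|---|
| green | 300 mM | 600 mM |  |  |
| grey | 150 mM | 450 mM |  |  |
| amber | 300 mM | 600 mM | 150 mM |  |
| teal | 450 mM | 600 mM |  |  |
| violet | 620 mM | 600 mM |  | 5.8 min |

- green run (time / min: [product] / mM): 0.97: 48.3; 1.9: 85.9; 2.9: 118.2; 3.9: 145.3; 4.8: 167.8; 5.8: 185.6
- grey run (time / min: [product] / mM): 0.97: 22.3; 1.9: 38.2; 2.9: 53.2; 3.9: 66.6; 4.8: 77.8; 5.8: 86.5
- amber run (time / min: [product] / mM): 0.97: 197.8; 1.9: 236.7; 2.9: 269.2; 3.9: 295.0; 4.8: 314.3; 5.8: 334.9
- teal run (time / min: [product] / mM): 0.97: 67.1; 1.9: 119.3; 2.9: 166.2; 3.9: 202.3; 4.8: 230.7; 5.8: 257.6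

(readings scatter by 0.9 mM)

1. how the opening rate goes with [substrate] round the charge of the green run: the exponent of the rate at two percent of substrate gone to product (one fixed amount of product, the same in the runs compared)
2. how the opening rate goes with [coupling partner] round the charge of the green run: the exponent of the rate at two percent of substrate gone to product
3. the grey run starts with 150 mM less of substrate and of coupling partner than the green run, and with no product. Compared where both hold the same amount of substrate, once fifteen percent of what the grey run was charged with has turned into product, is the grey run faster, slower or alike (within a tenth)?
4. product in the violet run at 5.8 min, as a share of the substrate charged

- Overall: substrate + coupling partner -> product.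
- Constant volume, constant temperature.
- Bound and free are read together.
- An order is taken over about fifteen percent of the charge, up and down.

The amber run, charged with 150 mM of product, has made 185 mM by 5.8 min, and the green run has made 185.6 mM. That gap lies within the scatter, so I count product made and set product present aside. The grey charge equals the green run after 150 mM has reacted, so I expect those two alike at equal substrate.

Product made gives substrate and coupling partner left by subtraction, mole for mole. From the last green reading I take coupling partner left over substrate left, divide by that ratio at the charge, take the logarithm, and divide by the excess of coupling partner and by the time. This gives 0.341 /M/min. I call it the charge constant, the apparent second-order constant that carries a run from its charge to a reading.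

The violet charges nearly match, so I treat both as their mean, 610 mM. The amount left is then the inverse of the inverse mean plus constant times time. The green constant gives 334 mM of product, or 53.8% of the substrate charged.

The weak link is carrying the green constant over to a heavier flask. The grey run gives 0.371 /M/min, more than green. The teal run gives 0.332 /M/min, less than green by 0.00900 /M/min, while one standard deviation on the last teal reading moves that constant by 0.00236 /M/min. In these three runs the constant falls as the charge rises, so I read the two orders as summing to less than two. I draw a line through the grey and teal constants against total charge and extend it to the violet total of 1220 mM, which gives 0.317 /M/min. Going round again with this value gives 322 mM, and I commit to 52.0%.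

The forecast gives a substrate order of 0.8, a coupling-partner order of 0.7, alike for grey against green and 52% for violet, and it holds that “Added product therefore does nothing”.

The flask gives a substrate order of 0.91, a coupling-partner order of 0.73, alike for grey against green and 52.3% for violet.

    substrate + coupling partner → product + by-product (0.5310 /M/min)
    substrate + coupling partner ⇌ idle substrate-reagent adduct, settled at all times (0.9080 /M)

Worked back from that share, the charge constant of the violet run is 0.321 /M/min. The same violet flask with the association taken away reaches 64.2%, and its charge constant comes to 0.531 /M/min. The association with idle substrate-reagent adduct holds the constant lower than that, since the adduct counts in the charge and does not react, and it costs the violet run 12 percentage points of product.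

(The earlier runs and the new flask stem from a simulated flask with constants of no real substance; scatter was added.)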